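The runs are simulated for an exercise; the scatter is artificial.

The pitfall with a target that stops rising is to plan a longer run. In the maple run the readings from 5.00 d to 12.0 d stay between 22 % and 24 %, inside the scatter of 1.5 percentage points, so for the next run I looked for a change of recipe instead.

common to all: gas 200 mM (held)

| charge | solid substrate | second nucleophile | remark | time |
|---|---|---|---|---|
| maple | 0.59 M | 1 equiv | run made earlier |  |
| alder | 1.3 M | 1 equiv | run made earlier |  |
| flask | 0.88 M | 1.00 equiv |  | 10 d |

- maple (time / d: target / %): 2.50: 19; 5.00: 24; 8.00: 22; 10.0: 22; 12.0: 24
- alder (time / d: target / %): 1.04: 3; 1.67: 6; 3.00: 13; 6.00: 18; 12.0: 16

(each reading ± 1.5 percentage points)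

- solid, in amounts per volume of the solution: solid substrate
- at the start none of first nucleophile is dissolved
- reactions considered so far: starting material -> intermediate; solid substrate <-> starting material; first nucleophile + intermediate -> target; second nucleophile + intermediate -> other capture product; intermediate -> solvolysis product; gas <-> first nucleophile
- at the start none of the solid substrate is in solution

1. the target standing at 10 d, as a percentage of the solid substrate charged
2. the change that raises the amount of target at 10 d, in percent of the solid substrate charged most ("none" if none brings more than 2 percentage points) (Wednesday's / Saturday's / Sunday's / Thursday's / none)
3. amount of target at 10 d, in percent of the solid substrate charged, after Thursday's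

- Wednesday's: doubling the saturation concentration of gas, all else as stated
- Saturday's: doubling the transfer coefficient of the gas, all else as stated
- Sunday's: doubling the dissolution coefficient of the solid substrate, all else as stated
- Thursday's: doubling the amount of second nucleophile, all else as stated

I followed one molecule of intermediate. It can meet first nucleophile and give target, meet second nucleophile and give other capture product, or undergo solvolysis, and its chances go as the rates of these steps. The molecules lost per molecule of target are therefore the two loss rates over the capture rate. At a fixed 1 equiv, [second nucleophile] grows with the charge, so these odds should rise linearly with the charge, and [first nucleophile] divides them.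

I read plateaus of 23.0 % for maple and 17.0 % for alder. These give odds of 3.35 and 4.88, a slope of 2.16 /M. For the flask I reckoned from this line waste odds of 3.97, intermediate lost per molecule of target, an inverse selectivity factor, and so 20.1 % target.

Thursday's adds 1.90 to the flask's odds, giving 14.5 %. Wednesday's, if [first nucleophile] follows the saturation concentration of 200 mM, halves them, giving 33.5 %. The two coefficients do not enter my odds, and Wednesday's figure stands higher than the flask's 20.1 % and Thursday's 14.5 %, so I would change the gas.

The forecast gave 20.5 %, Wednesday's and 14 % after Thursday's, reasoning that “Doubling gas saturation roughly doubles dissolved first nucleophile”.

The flask gave 19.9 %, and Wednesday's gained most at 13 points, while Saturday's moved it 0.095 points, Sunday's −0.038 points, and Thursday's left 12.8 %.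

    starting material → intermediate (k = 0.0560 /h)
    solid substrate ⇌ starting material, rate k2*(cs2 - [starting material]) while solid is left; crystals form when [starting material] > cs2 (solubility = 0.350 M, k = 0.210 /h)
    first nucleophile + intermediate → target (k = 20.0 /M/h)
    second nucleophile + intermediate → other capture product (k = 14.0 /M/h)
    intermediate → solvolysis product (k = 6.70 /h)
    gas ⇌ first nucleophile, rate k6*(csat - [first nucleophile]) (kL = 1.30 /h)

At 1.00 d the flask already held 0.198 M first nucleophile, close to the saturation value of 200 mM. Its waste odds came to 4.03. The same line, carried to the neighbouring flask at 2.2 M with the equivalents held, gives odds of 6.83 and 12.8 % target. That neighbouring flask ended at 13.3 % target.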